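**Retrosynthetic overview** (target atoms numbered as in 1H-isochromene: O2, C1, C3, C4, C4a, C5–C8, C8a; ring A = pyran, ring B = carbocycle)
1. Target 24 ⇐ removal of the aryl silyl ether ⇐ acylation of the secondary C6–OH of diol 21 with acid 4 (made from 2,4-dihydroxy-6-methylbenzaldehyde 1).
2. Ring B, formed last: C7–C8 bond by a carbene-catalysed intramolecular crossed benzoin reaction of pyran aldehyde 19. The enabling feature is the α-ketol C8(=O)–C7(OH)(CH3) of ring B: in 19 both carbons are carbonyl carbons (formyl C8 on C8a, acetyl C7 in the side chain), held cis by the C8a=C4a bond of ring A, so an acyl anion equivalent at C8 closes a six-membered ring.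
3. Ring A, formed first: O2–C1 bond by oxa-6π electrocyclization of the (Z)-dienone 17, obtained by Stille coupling (C4a–C8a bond) of the (Z)-β-iodoenone 14 with stannane 16.
4. 14 ⇐ HI addition to ynone 13 ⇐ acyl Sonogashira coupling of alkyne 11 with (2E)-but-2-enoyl chloride 12; 11 ⇐ methyl (S)-glycidate 5 + ethynyl(trimethyl)silane 6, so C6 comes from the chiral pool.

Key step: step 12

Assumption: the (5aS,10bR) antipode of the aminoindanol-derived triazolium salt is taken to direct C8 to the Re face of the C7 ketone of 19; if the sense of induction is the opposite, the (5aR,10bS) salt is used with no other change.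

**Step 1**
Reactants: 1 2,4-dihydroxy-6-methylbenzaldehyde
Product: 2 2-hydroxy-6-methyl-4-{[tri(propan-2-yl)silyl]oxy}benzaldehyde
Conditions: i-Pr3SiCl (1.05 equiv), imidazole, DMF, 0 °C
Reagents that add atoms: chlorotri(propan-2-yl)silane, CC(C)[Si](Cl)(C(C)C)C(C)C
Why: The 4-hydroxyl is the more acidic and unhindered phenol while the 2-hydroxyl is tied up in a hydrogen bond to the formyl group, so silyl ether formation with one equivalent of silyl chloride should occur at O-4 only.

**Step 2**
Reactants: 2 2-hydroxy-6-methyl-4-{[tri(propan-2-yl)silyl]oxy}benzaldehyde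
Product: 3 2-methoxy-6-methyl-4-{[tri(propan-2-yl)silyl]oxy}benzaldehyde
Conditions: MeI, K2CO3, acetone, 40 °C
Reagents that add atoms: iodomethane, CI
Why: Williamson ether synthesis on the remaining chelated phenol; the hindered aryl triisopropylsilyl ether should survive carbonate in acetone.

**Step 3**
Reactants: 3 2-methoxy-6-methyl-4-{[tri(propan-2-yl)silyl]oxy}benzaldehyde
Product: 4 2-methoxy-6-methyl-4-{[tri(propan-2-yl)silyl]oxy}benzoic acid
Conditions: NaClO2, NaH2PO4, 2-methylbut-2-ene, t-BuOH/H2O, 0 → 23 °C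
Reagents that add atoms: sodium chlorite, [Na+].[O-]Cl=O
Why: Pinnick oxidation converts the hindered, electron-rich aldehyde to the acid under buffered conditions, and the alkene scavenger removes hypochlorous acid before it can chlorinate the arene.

**Step 4**
Reactants: 5 methyl (2S)-oxirane-2-carboxylate; 6 ethynyl(trimethyl)silane
Product: 8 methyl (2S)-2-hydroxypent-4-ynoate, via the C-silyl alkyne 7 (not isolated)
Conditions: 6, n-BuLi, THF, −78 °C; BF3·OEt2; 5, −78 °C; aq. NH4Cl; then K2CO3 (cat.), MeOH, 0 °C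
Reagents that add atoms: none
Why: Yamaguchi–Hirao alkynylation: the lithium alkynyltrifluoroborate opens the epoxide by SN2 attack at the unsubstituted C3, the ester is untouched at −78 °C and the C2 stereocenter (later C6) is not involved, after which methanolysis removes the C-silyl group.

**Step 5**
Reactants: 8 methyl (2S)-2-hydroxypent-4-ynoate
Product: 9 methyl (2S)-2-{[tert-butyl(dimethyl)silyl]oxy}pent-4-ynoate
Conditions: t-BuMe2SiCl, imidazole, DMF, 23 °C
Reagents that add atoms: tert-butyl(chloro)dimethylsilane, CC(C)(C)[Si](C)(C)Cl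
Why: Standard silyl ether formation on the secondary alcohol; this group should survive the Grignard reagent, acetic acid and dilute aqueous acid that follow.

**Step 6**
Reactants: 9 methyl (2S)-2-{[tert-butyl(dimethyl)silyl]oxy}pent-4-ynoate
Product: 10 (2S)-2-{[tert-butyl(dimethyl)silyl]oxy}-N-methoxy-N-methylpent-4-ynamide
Conditions: MeNH(OMe)·HCl, i-PrMgCl, THF, −20 °C
Reagents that add atoms: N,O-dimethylhydroxylamine hydrochloride, CNOC.Cl
Why: Aminolysis of the ester by the chloromagnesium amide (Weinreb amide synthesis); one equivalent of base is taken up by the alkyne C–H and the low temperature should keep the α-stereocenter intact.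

**Step 7**
Reactants: 10 (2S)-2-{[tert-butyl(dimethyl)silyl]oxy}-N-methoxy-N-methylpent-4-ynamide
Product: 11 (3S)-3-{[tert-butyl(dimethyl)silyl]oxy}hex-5-yn-2-one
Conditions: MeMgBr (3 equiv), THF, 0 °C; aq. NH4Cl
Reagents that add atoms: methylmagnesium bromide, C[Mg]Br
Why: Weinreb ketone synthesis: the magnesium-chelated tetrahedral adduct does not collapse before work-up, so only one methyl group is delivered.

**Step 8**
Reactants: 11 (3S)-3-{[tert-butyl(dimethyl)silyl]oxy}hex-5-yn-2-one; 12 (2E)-but-2-enoyl chloride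
Product: 13 (3S,8E)-3-{[tert-butyl(dimethyl)silyl]oxy}dec-8-en-5-yne-2,7-dione
Conditions: PdCl2(PPh3)2 (2 mol%), CuI (4 mol%), Et3N (1.1 equiv), THF, 0 → 23 °C
Reagents that add atoms: none
Why: Acyl Sonogashira coupling of the copper acetylide with the acylpalladium chloride; only one equivalent of amine is used at low temperature to limit ketene formation from the acid chloride.

**Step 9**
Reactants: 13 (3S,8E)-3-{[tert-butyl(dimethyl)silyl]oxy}dec-8-en-5-yne-2,7-dione
Product: 14 (3S,5Z,8E)-3-{[tert-butyl(dimethyl)silyl]oxy}-5-iododeca-5,8-diene-2,7-dione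
Conditions: NaI (3 equiv), AcOH, 23 °C
Reagents that add atoms: sodium iodide, [Na+].[I-]
Why: Conjugate hydroiodination of the ynone: iodide adds to the alkyne carbon β to the carbonyl and the allenol is protonated anti, which should give the (Z)-β-iodoenone, while any HI adduct of the weaker crotonyl acceptor reverts.

**Step 10**
Reactants: 15 2-bromo-3,3-diethoxyprop-1-ene
Product: 16 tributyl(3,3-diethoxyprop-1-en-2-yl)stannane
Conditions: t-BuLi (2.1 equiv), Et2O, −78 °C; Bu3SnCl, −78 → 0 °C
Reagents that add atoms: tributyl(chloro)stannane, CCCC[Sn](Cl)(CCCC)CCCC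
Why: Bromine–lithium exchange followed by stannylation of the alkenyllithium.

**Step 11**
Reactants: 14 (3S,5Z,8E)-3-{[tert-butyl(dimethyl)silyl]oxy}-5-iododeca-5,8-diene-2,7-dione; 16 tributyl(3,3-diethoxyprop-1-en-2-yl)stannane
Product: 19 4-[(2S)-2-{[tert-butyl(dimethyl)silyl]oxy}-3-oxobutyl]-6-[(1E)-prop-1-en-1-yl]-2H-pyran-3-carbaldehyde, via the Z-dienone acetal 17 (not isolated), via the 2H-pyran acetal 18 (not isolated)
Conditions: Pd2(dba)3 (2.5 mol%), AsPh3 (20 mol%), CuI (10 mol%), DMF, 23 °C, dark; then 1 M aq. HCl, THF, 0 °C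
Reagents that add atoms: water, O
Why: Stille coupling with retention of alkene geometry puts the new alkenyl group (C8a) cis to the C3 carbonyl, so the 1-oxatriene 17 should close by thermal oxa-6π electrocyclization (O2–C1 bond, ring A), and hydrolysis of the allylic acetal then gives the formyl group whose push–pull conjugation with the dienyl ether holds the 2H-pyran form.

**Step 12**
Reactants: 19 4-[(2S)-2-{[tert-butyl(dimethyl)silyl]oxy}-3-oxobutyl]-6-[(1E)-prop-1-en-1-yl]-2H-pyran-3-carbaldehyde
Product: 20 (6S,7S)-6-{[tert-butyl(dimethyl)silyl]oxy}-7-hydroxy-7-methyl-3-[(1E)-prop-1-en-1-yl]-6,7-dihydro-1H-isochromen-8(5H)-one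
Conditions: (5aS,10bR)-5a,10b-dihydro-2-(pentafluorophenyl)-4H,6H-indeno[2,1-b][1,2,4]triazolo[4,3-d][1,4]oxazin-2-ium tetrafluoroborate (C18H11BF9N3O, 15 mol%), i-Pr2NEt (15 mol%), toluene (0.05 M), 23 °C
Reagents that add atoms: none
Why: The carbene formed from the triazolium salt adds to the C8 formyl group and proton transfer gives the Breslow enaminol, an acyl anion equivalent (polarity reversal at C8) whose carbon attacks the C7 ketone, after which the adduct releases the carbene and the α-ketol. The closest known reaction type is the carbene-catalysed intramolecular crossed aldehyde–ketone benzoin cyclization of 2-(3-oxobutyl)benzaldehydes to 2-hydroxy-2-methyl-1-tetralones, with the benzene ring replaced here by the C8a=C4a bond of ring A. Ring B closes in the 6-exo-trig mode. The new quaternary stereocenter C7 is controlled by the chiral aminoindanol backbone of the catalyst, which should direct C8 to the Re face of the ketone and so give (7S) with the hydroxyl cis to the C6 silyloxy group, while the resident C6 stereocenter keeps its bulky substituent pseudo-equatorial. The step needs benzoin addition to win over homoenolate β-protonation and intermolecular self-condensation: C4a is fully substituted and part of the electron-rich dienyl ether, no proton source or other electrophile is present, C7 is the only carbonyl within reach, and the hindered aldehyde is kept dilute.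

**Step 13**
Reactants: 20 (6S,7S)-6-{[tert-butyl(dimethyl)silyl]oxy}-7-hydroxy-7-methyl-3-[(1E)-prop-1-en-1-yl]-6,7-dihydro-1H-isochromen-8(5H)-one
Product: 21 (6S,7S)-6,7-dihydroxy-7-methyl-3-[(1E)-prop-1-en-1-yl]-6,7-dihydro-1H-isochromen-8(5H)-one
Conditions: HF·pyridine, pyridine, THF, 0 → 23 °C
Reagents that add atoms: none
Why: Fluoride cleaves the Si–O bond; buffered hydrogen fluoride is used instead of a basic fluoride source to avoid retro-benzoin or α-ketol shifts of the tertiary α-hydroxy ketone.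

**Step 14**
Reactants: 21 (6S,7S)-6,7-dihydroxy-7-methyl-3-[(1E)-prop-1-en-1-yl]-6,7-dihydro-1H-isochromen-8(5H)-one; 4 2-methoxy-6-methyl-4-{[tri(propan-2-yl)silyl]oxy}benzoic acid
Product: 23 (6S,7S)-7-hydroxy-7-methyl-8-oxo-3-[(1E)-prop-1-en-1-yl]-5,6,7,8-tetrahydro-1H-isochromen-6-yl 2-methoxy-6-methyl-4-{[tri(propan-2-yl)silyl]oxy}benzoate, via the acid chloride 22 (not isolated)
Conditions: 4, (COCl)2, cat. DMF, CH2Cl2, 0 → 23 °C, evaporate; then 21, DMAP (0.5 equiv), Et3N, CH2Cl2, 0 → 35 °C
Reagents that add atoms: none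
Why: DMAP-catalysed acyl transfer from the acid chloride should take place at the secondary C6 hydroxyl only, because the tertiary C7 hydroxyl next to the ketone is far less nucleophilic.

**Step 15**
Reactants: 23 (6S,7S)-7-hydroxy-7-methyl-8-oxo-3-[(1E)-prop-1-en-1-yl]-5,6,7,8-tetrahydro-1H-isochromen-6-yl 2-methoxy-6-methyl-4-{[tri(propan-2-yl)silyl]oxy}benzoate
Product: 24 comazaphilone G, (6S,7S)-7-hydroxy-7-methyl-8-oxo-3-[(1E)-prop-1-en-1-yl]-5,6,7,8-tetrahydro-1H-isochromen-6-yl 4-hydroxy-2-methoxy-6-methylbenzoate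
Conditions: Bu4NF (1.1 equiv), AcOH (1.2 equiv), THF, 0 °C
Reagents that add atoms: none
Why: Fluoride-induced cleavage of the aryl silyl ether, buffered with acetic acid so that the phenoxide is protonated at once and the hindered benzoate and the α-ketol are not exposed to base.

**Compound list**
1 | 2,4-dihydroxy-6-methylbenzaldehyde | Cc1cc(O)cc(O)c1C=O | starting material
2 | 2-hydroxy-6-methyl-4-{[tri(propan-2-yl)silyl]oxy}benzaldehyde | Cc1cc(O[Si](C(C)C)(C(C)C)C(C)C)cc(O)c1C=O | intermediate
3 | 2-methoxy-6-methyl-4-{[tri(propan-2-yl)silyl]oxy}benzaldehyde | COc1cc(O[Si](C(C)C)(C(C)C)C(C)C)cc(C)c1C=O | intermediate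
4 | 2-methoxy-6-methyl-4-{[tri(propan-2-yl)silyl]oxy}benzoic acid | COc1cc(O[Si](C(C)C)(C(C)C)C(C)C)cc(C)c1C(=O)O | intermediate
5 | methyl (2S)-oxirane-2-carboxylate | COC(=O)[C@@H]1CO1 | starting material
6 | ethynyl(trimethyl)silane | C#C[Si](C)(C)C | starting material
7 | methyl (2S)-2-hydroxy-5-(trimethylsilyl)pent-4-ynoate | COC(=O)[C@@H](O)CC#C[Si](C)(C)C | intermediate
8 | methyl (2S)-2-hydroxypent-4-ynoate | COC(=O)[C@@H](O)CC#C | intermediate
9 | methyl (2S)-2-{[tert-butyl(dimethyl)silyl]oxy}pent-4-ynoate | COC(=O)[C@@H](O[Si](C)(C)C(C)(C)C)CC#C | intermediate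
10 | (2S)-2-{[tert-butyl(dimethyl)silyl]oxy}-N-methoxy-N-methylpent-4-ynamide | CON(C)C(=O)[C@@H](O[Si](C)(C)C(C)(C)C)CC#C | intermediate
11 | (3S)-3-{[tert-butyl(dimethyl)silyl]oxy}hex-5-yn-2-one | CC(=O)[C@@H](O[Si](C)(C)C(C)(C)C)CC#C | intermediate
12 | (2E)-but-2-enoyl chloride | C/C=C/C(Cl)=O | starting material
13 | (3S,8E)-3-{[tert-butyl(dimethyl)silyl]oxy}dec-8-en-5-yne-2,7-dione | CC(=O)[C@@H](O[Si](C)(C)C(C)(C)C)CC#CC(=O)/C=C/C | intermediate
14 | (3S,5Z,8E)-3-{[tert-butyl(dimethyl)silyl]oxy}-5-iododeca-5,8-diene-2,7-dione | CC(=O)[C@@H](O[Si](C)(C)C(C)(C)C)C/C(I)=C/C(=O)/C=C/C | intermediate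
15 | 2-bromo-3,3-diethoxyprop-1-ene | C=C(Br)C(OCC)OCC | starting material
16 | tributyl(3,3-diethoxyprop-1-en-2-yl)stannane | CCCC[Sn](CCCC)(CCCC)C(=C)C(OCC)OCC | intermediate
17 | (3S,5Z,8E)-3-{[tert-butyl(dimethyl)silyl]oxy}-5-(3,3-diethoxyprop-1-en-2-yl)deca-5,8-diene-2,7-dione | CC(=O)[C@@H](O[Si](C)(C)C(C)(C)C)C/C(C(=C)C(OCC)OCC)=C/C(=O)/C=C/C | intermediate
18 | (3S)-3-{[tert-butyl(dimethyl)silyl]oxy}-4-{3-(diethoxymethyl)-6-[(1E)-prop-1-en-1-yl]-2H-pyran-4-yl}butan-2-one | C/C=C/C1=CC(C[C@H](O[Si](C)(C)C(C)(C)C)C(C)=O)=C(C(OCC)OCC)CO1 | intermediate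
19 | 4-[(2S)-2-{[tert-butyl(dimethyl)silyl]oxy}-3-oxobutyl]-6-[(1E)-prop-1-en-1-yl]-2H-pyran-3-carbaldehyde | C/C=C/C1=CC(C[C@H](O[Si](C)(C)C(C)(C)C)C(C)=O)=C(C=O)CO1 | intermediate
20 | (6S,7S)-6-{[tert-butyl(dimethyl)silyl]oxy}-7-hydroxy-7-methyl-3-[(1E)-prop-1-en-1-yl]-6,7-dihydro-1H-isochromen-8(5H)-one | C/C=C/C1=CC2=C(CO1)C(=O)[C@@](C)(O)[C@@H](O[Si](C)(C)C(C)(C)C)C2 | intermediate
21 | (6S,7S)-6,7-dihydroxy-7-methyl-3-[(1E)-prop-1-en-1-yl]-6,7-dihydro-1H-isochromen-8(5H)-one | C/C=C/C1=CC2=C(CO1)C(=O)[C@@](C)(O)[C@@H](O)C2 | intermediate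
22 | 2-methoxy-6-methyl-4-{[tri(propan-2-yl)silyl]oxy}benzoyl chloride | COc1cc(O[Si](C(C)C)(C(C)C)C(C)C)cc(C)c1C(Cl)=O | intermediate
23 | (6S,7S)-7-hydroxy-7-methyl-8-oxo-3-[(1E)-prop-1-en-1-yl]-5,6,7,8-tetrahydro-1H-isochromen-6-yl 2-methoxy-6-methyl-4-{[tri(propan-2-yl)silyl]oxy}benzoate | C/C=C/C1=CC2=C(CO1)C(=O)[C@@](C)(O)[C@@H](OC(=O)c1c(C)cc(O[Si](C(C)C)(C(C)C)C(C)C)cc1OC)C2 | intermediate
24 | comazaphilone G | C/C=C/C1=CC2=C(CO1)C(=O)[C@@](C)(O)[C@@H](OC(=O)c1c(C)cc(O)cc1OC)C2 | target

**Totals**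
Total step count: 15. Longest linear sequence: 11 steps (steps 4–9 and 11–15, from 5).

**Steps most likely to fail**

Step 11. Transmetalation of the α-branched, acetal-bearing alkenylstannane may be slow. Protodestannylation and Z-to-E isomerization of the iodoenone or of the dienone would then take over, and the E isomer cannot electrocyclize. The fallback sets out from 14 and introduces C8 only after ring A exists. Stille coupling of 14 with commercial tributyl(ethenyl)stannane (Pd2(dba)3, AsPh3, DMF) should give the trienone (3S,5Z,8E)-3-{[tert-butyl(dimethyl)silyl]oxy}-5-ethenyldeca-5,8-diene-2,7-dione F1, which should electrocyclize to (3S)-3-{[tert-butyl(dimethyl)silyl]oxy}-4-{6-[(1E)-prop-1-en-1-yl]-2H-pyran-4-yl}butan-2-one F2. Vilsmeier–Haack formylation (POCl3, DMF, CH2Cl2, 0 °C; aq. NaOAc) at C8a, the terminal carbon of the dienyl ether, should then give 19, where the fallback rejoins the route.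

Step 12. The hindered, electron-rich vinylogous formate may be slow to form the Breslow intermediate. The dipole-minimized conformer of the α-silyloxy ketone may also oppose the catalyst and erode facial selectivity at C7. The fallback sets out from 19 and uses substrate control instead of catalyst control. HF·pyridine should remove the silyl ether to give 4-[(2S)-2-hydroxy-3-oxobutyl]-6-[(1E)-prop-1-en-1-yl]-2H-pyran-3-carbaldehyde F3. An achiral carbene, from 6,7-dihydro-2-(pentafluorophenyl)-5H-pyrrolo[2,1-c][1,2,4]triazol-2-ium tetrafluoroborate (C11H7BF9N3) and i-Pr2NEt in toluene, should then close ring B. The free α-hydroxy ketone should react through its hydrogen-bonded syn-periplanar conformer, and the tethered acyl anion can only add from the side of C5, which places the new C7 hydroxyl cis to the C6 hydroxyl. The fallback rejoins the route at 21, so steps 12 and 13 are replaced.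

Step 8. Triethylamine may dehydrochlorinate the γ-enolizable acid chloride to a vinylketene, and amine may add to the cross-conjugated ynone. The fallback sets out from 11 and forms the same C–C bond at the alcohol oxidation level. Addition of the zinc acetylide of 11 to (2E)-but-2-enal (Zn(OTf)2, Et3N, toluene, 23 °C) should give (3S,8E)-3-{[tert-butyl(dimethyl)silyl]oxy}-7-hydroxydec-8-en-5-yn-2-one F4 as a mixture of carbinol epimers, which does not matter. Oxidation of this propargylic and allylic alcohol with MnO2 in CH2Cl2 should give 13, where the fallback rejoins the route.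

**Further compounds**
F1 | step 11 | (3S,5Z,8E)-3-{[tert-butyl(dimethyl)silyl]oxy}-5-ethenyldeca-5,8-diene-2,7-dione | CC(=O)[C@@H](O[Si](C)(C)C(C)(C)C)C/C(C=C)=C/C(=O)/C=C/C
F2 | step 11 | (3S)-3-{[tert-butyl(dimethyl)silyl]oxy}-4-{6-[(1E)-prop-1-en-1-yl]-2H-pyran-4-yl}butan-2-one | C/C=C/C1=CC(C[C@H](O[Si](C)(C)C(C)(C)C)C(C)=O)=CCO1
F3 | step 12 | 4-[(2S)-2-hydroxy-3-oxobutyl]-6-[(1E)-prop-1-en-1-yl]-2H-pyran-3-carbaldehyde | C/C=C/C1=CC(C[C@H](O)C(C)=O)=C(C=O)CO1
F4 | step 8 | (3S,8E)-3-{[tert-butyl(dimethyl)silyl]oxy}-7-hydroxydec-8-en-5-yn-2-one | CC(=O)[C@@H](O[Si](C)(C)C(C)(C)C)CC#CC(O)/C=C/C
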